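**Plan**

- Retrosynthesis: remove the two acyl groups and the PMB ether, open the lactone at C11–C12 (alkyne + CO), return the enal to a C14 alcohol with a C1=C2 bond, then cut C3–C4 by a retro-oxy-Cope that re-forms a C1–C6 bond.
- The resulting six-membered ring is cut at C1–C6 (allylchromium + aldehyde), C7–C11 (epoxide + acetylide) and C9–C10 (aldol).
- Forward: acyclic C6–C10 chain, then the ring C1–C10–C9–C8–C7–C6 (not present in the target), then its four-atom expansion to the ten-membered carbocycle, then lactone, enal and esters.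
- Enabling feature: C3 and C4 are the termini of the 1,5-enyne C3=C2–C1–C6(O)–C5≡C4. Its middle bond C1–C6 bridges C7–C10, and C6 bears the future lactone oxygen. An alkoxide there drives a [3,3] shift that trades C1–C6 for C3–C4 and leaves the C4=C5 enone.
- Stereochemistry: C9 from an Evans aldol; C8 and C7 from a Sharpless epoxidation and its invertive opening; C6 from reduction of the C6 ketone.
- Both ring-cis alkenes are set under control: C4=C5 by protonation of the allenolate, C1=C10 by thermodynamic conjugation of the aldehyde.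

Key step: step 16

Remark: target (germacrane) numbering C1–C15 is used for every intermediate; the configurations drawn at C1, C6 and C10 of compounds 19–33 are the expected major ones and are assumed to be inconsequential, because C6 is re-set in step 17 and C1 and C10 become sp2.

**Route**

Step 1
Reactants: 1 (S)-4-benzyl-1,3-oxazolidin-2-one; 2 (E)-but-2-enoyl chloride
Product: 3 (4S)-4-benzyl-3-[(2E)-but-2-enoyl]-1,3-oxazolidin-2-one
Conditions: n-BuLi, THF, −78 °C; then 2, −78 to 0 °C
Reagents that add atoms: none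
Why: N-acylation of the lithiated Evans auxiliary by the acid chloride is standard and leaves the (E)-alkene untouched.

Step 2
Reactants: 3 N-crotonyl oxazolidinone; 4 ethyl (E)-4-oxobut-2-enoate
Product: 6 ethyl (2E,4R,5S)-5-{[(4S)-4-benzyl-2-oxo-1,3-oxazolidin-3-yl]carbonyl}-4-hydroxyhepta-2,6-dienoate, via dibutylboron dienolate 5 (not isolated)
Conditions: Bu2BOTf, Et3N, CH2Cl2, −78 to 0 °C; then 4, −78 °C; pH 7 buffer/MeOH
Reagents that add atoms: none
Why: Evans syn-aldol reaction of the boron (Z)-dienolate through a Zimmerman–Traxler chair, in which the (S)-benzyl auxiliary fixes the carbinol centre C9 and the aldehyde of 4 reacts in preference to its enoate (the C10 centre formed is destroyed later).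

Step 3
Reactants: 6 aldol adduct
Product: 7 ethyl (2E,4R,5R)-4-hydroxy-5-(hydroxymethyl)hepta-2,6-dienoate
Conditions: NaBH4, THF–H2O (4:1), 0 °C to rt
Reagents that add atoms: none
Why: reductive cleavage of the N-acyloxazolidinone by borohydride gives the primary alcohol and returns the auxiliary, while the less electrophilic conjugated ethyl ester survives.

Step 4
Reactants: 7 diol
Product: 8 ethyl (2E)-3-[(4R,5R)-5-ethenyl-2,2-dimethyl-1,3-dioxan-4-yl]prop-2-enoate
Conditions: Me2C(OMe)2, PPTS (cat.), CH2Cl2, rt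
Reagents that add atoms: 2,2-dimethoxypropane COC(C)(C)OC
Why: acid-catalysed transketalisation closes the 1,3-dioxane (acetonide) that masks O9 and O14 together until step 19.

Step 5
Reactants: 8 acetonide ester
Product: 9 (2E)-3-[(4R,5R)-5-ethenyl-2,2-dimethyl-1,3-dioxan-4-yl]prop-2-en-1-ol
Conditions: iBu2AlH (2.5 equiv), CH2Cl2, −78 °C; Rochelle salt
Reagents that add atoms: none
Why: 1,2-reduction of the enoate by the aluminium hydride gives the (E)-allylic alcohol needed for directed epoxidation.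

Step 6
Reactants: 9 allylic alcohol
Product: 10 {(2R,3R)-3-[(4S,5R)-5-ethenyl-2,2-dimethyl-1,3-dioxan-4-yl]oxiran-2-yl}methanol
Conditions: Ti(OiPr)4 (10 mol%), D-(−)-diethyl tartrate (12 mol%), t-BuOOH, 4 Å MS, CH2Cl2, −20 °C
Reagents that add atoms: tert-butyl hydroperoxide CC(C)(C)OO
Why: Sharpless asymmetric epoxidation under reagent control (the D-(−)-tartrate gives the (2R,3R)-epoxy alcohol) sets C8 directly and C7 after inversion, and the isolated vinyl group is not touched by the titanium–tartrate system.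

Step 7
Reactants: 10 epoxy alcohol; 11 (Z)-1,4-dichlorobut-2-ene
Product: 12 {(2R,3R)-3-[(4S,5R)-5-[(1E)-3-chloroprop-1-en-1-yl]-2,2-dimethyl-1,3-dioxan-4-yl]oxiran-2-yl}methanol
Conditions: 11 (3 equiv), second-generation Grubbs catalyst (5 mol%), CH2Cl2, 40 °C
Reagents that add atoms: none
Why: olefin cross-metathesis of the terminal vinyl group with the symmetrical dichloride brings in C3 as an (E)-allylic chloride, the epoxy alcohol being inert to the ruthenium carbene.

Step 8
Reactants: 12 allylic chloride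
Product: 13 triethylsilyl ether of 12 (C6–OSiEt3)
Conditions: Et3SiCl, imidazole, CH2Cl2, 0 °C
Reagents that add atoms: chlorotriethylsilane CC[Si](Cl)(CC)CC
Why: silylation of the primary alcohol removes the acidic proton before the Lewis-acid-mediated acetylide opening.

Step 9
Reactants: 13 epoxy silyl ether; 14 ethynyltrimethylsilane
Product: 16 (1S,2S)-1-[(4S,5R)-5-[(1E)-3-chloroprop-1-en-1-yl]-2,2-dimethyl-1,3-dioxan-4-yl]-2-{[(triethylsilyl)oxy]methyl}-4-(trimethylsilyl)but-3-yn-1-ol, via lithium (trimethylsilyl)acetylide 15 (not isolated)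
Conditions: 14, n-BuLi, THF, −78 °C; BF3·OEt2; then 13, −78 °C
Reagents that add atoms: none
Why: Yamaguchi alkynylation opens the trans-epoxide by SN2 attack at C7, the end remote from the branched dioxanyl carbon, with inversion, which gives the anti C7/C8 and syn C8/C9 relationships of the target (the allylic chloride is inert at −78 °C).

Step 10
Reactants: 16 homopropargylic alcohol
Product: 18 (2S,3S)-3-[(tert-butyldimethylsilyl)oxy]-3-[(4S,5R)-5-[(1E)-3-chloroprop-1-en-1-yl]-2,2-dimethyl-1,3-dioxan-4-yl]-2-[(trimethylsilyl)ethynyl]propan-1-ol, via bis-silyl ether 17 (not isolated)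
Conditions: TBSOTf, 2,6-lutidine, CH2Cl2, −78 to 0 °C; then MeOH, PPTS, 0 °C
Reagents that add atoms: tert-butyldimethylsilyl trifluoromethanesulfonate CC(C)(C)[Si](C)(C)OS(=O)(=O)C(F)(F)F
Why: the hindered C8 alcohol is capped as the robust TBS ether and mild acidic methanolysis then cleaves only the far more labile primary triethylsilyl ether.

Step 11
Reactants: 18 primary alcohol
Product: 19 (2R,3S)-3-[(tert-butyldimethylsilyl)oxy]-3-[(4S,5R)-5-[(1E)-3-chloroprop-1-en-1-yl]-2,2-dimethyl-1,3-dioxan-4-yl]-2-[(trimethylsilyl)ethynyl]propanal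
Conditions: Dess–Martin periodinane, NaHCO3, CH2Cl2, 0 °C
Reagents that add atoms: none
Why: buffered Dess–Martin oxidation gives the aldehyde without base, so the α-alkynyl centre C7 is not epimerised and the β-silyloxy group is not eliminated.

Step 12
Reactants: 19 aldehyde
Product: 20 2-vinylcyclohexanol (ring C1–C10–C9–C8–C7–C6; C6–OH trans to C1-vinyl; C7 C≡C–SiMe3; C8 OTBS; O9/O14 acetonide)
Conditions: CrCl2 (6 equiv), NaI (cat.), THF–DMF, rt, 0.01 M
Reagents that add atoms: none
Why: intramolecular Nozaki–Hiyama (Barbier-type) allylation, in which the allylchromium adds through its γ-carbon C1 to the aldehyde in a six-membered chair transition state, closes the temporary C1–C6 bond and leaves the vinyl group C2=C3 on C1 trans to the new hydroxyl.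

Step 13
Reactants: 20 cyclohexanol
Product: 21 2-vinylcyclohexanone (C6 ketone; C1 vinyl; C7 C≡C–SiMe3; C8 OTBS; O9/O14 acetonide)
Conditions: Dess–Martin periodinane, NaHCO3, CH2Cl2, 0 °C to rt
Reagents that add atoms: none
Why: base-free Dess–Martin oxidation gives the β,γ-unsaturated ketone without moving the vinyl double bond into conjugation.

Step 14
Reactants: 22 prop-2-yn-1-ol
Product: 23 1-methoxy-4-[(prop-2-yn-1-yloxy)methyl]benzene
Conditions: NaH, THF, 0 °C; 4-methoxybenzyl chloride, Bu4NI (cat.), rt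
Reagents that add atoms: 4-methoxybenzyl chloride COc1ccc(CCl)cc1
Why: Williamson etherification protects the future O15 as a PMB ether, the only group of the route that is removed oxidatively.

Step 15
Reactants: 21 ketone; 23 PMB propargyl ether
Product: 25 1-alkynyl-2-vinylcyclohexanol (C6: OH and C≡C–CH2OPMB; C1 vinyl trans to the alkynyl group; C7 C≡C–SiMe3; C8 OTBS; O9/O14 acetonide), via lithium acetylide 24 (not isolated)
Conditions: 23, n-BuLi, THF, −78 °C; CeCl3, −78 °C; then 21
Reagents that add atoms: none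
Why: 1,2-addition of the weakly basic cerium acetylide to the ketone gives the tertiary propargylic alcohol without enolising C7 or C1, attack anti to the C8 silyloxy group being expected (either C6 epimer can rearrange in step 16).

Step 16
Reactants: 25 1-alkynyl-2-vinylcyclohexanol
Product: 28 cyclodeca-2,5-dienone (C6 ketone; ring-cis C4=C5 bearing CH2OPMB; (E)-C1=C2; C7 C≡C–SiMe3; C8 OTBS; O9/O14 acetonide), via potassium alkoxide 26 (not isolated), via potassium allenolate 27 (not isolated)
Conditions: KH, 18-crown-6, THF, 0 °C to rt; AcOH/THF, −78 °C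
Reagents that add atoms: none
Why: The naked potassium alkoxide 26 undergoes a charge-accelerated [3,3]-sigmatropic shift (anionic acetylenic oxy-Cope) of the 1,5-enyne C3=C2–C1–C6(O−)–C5≡C4: the C1–C6 bond of the temporary six-membered ring breaks while the C3–C4 bond forms, and the cyclic allenolate 27 is protonated at C5 on quenching to give the conjugated enone. The closest known reaction type is the anionic oxy-Cope ring expansion of 1,2-divinyl- and 1-alkynyl-2-vinylcycloalkanols to medium-ring enones. The ten-membered ring is closed not end to end but by a four-atom ring expansion through a six-centre chair-like transition state in which the equatorial vinyl group lies gauche to the alkynyl group. No stereocentre is formed and C7, C8 and C9 are untouched; the C4=C5 geometry (C3 cis to C6) is set by protonation of the cyclic allenolate from the ring periphery, on the side of the exocyclic C15, and the transient C1=C2 geometry is of no consequence. The step needs site selectivity between the two 1,5-systems that share the alkoxide carbon, and the C1 vinyl group wins because the only other partner, the C7 alkyne, would have to bond at its SiMe3-bearing terminus and give a bis-allene, which is why the lactone carbons are carried as a silylated alkyne and not as an alkene. It also needs the rearrangement to outrun loss of the acetylide from the alkoxide, which 18-crown-6 at 0 °C and an acidic quench at −78 °C are chosen to secure.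

Step 17
Reactants: 28 dienone
Product: 30 allylic alcohol (C6–OH trans to the C7 ethynyl group; terminal alkyne at C7; otherwise as 28), via C-silylated allylic alcohol 29 (not isolated)
Conditions: NaBH4, CeCl3·7H2O, MeOH, −78 °C; then K2CO3, 0 °C to rt
Reagents that add atoms: none
Why: Luche 1,2-reduction, in which hydride is expected to add from the ring periphery so that O6 ends trans to the C8 silyloxy group (1,3-anti induction) and to C11, followed in the same flask by basic methanolysis of the alkynyl–silicon bond.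

Step 18
Reactants: 30 homopropargylic alcohol
Product: 31 trans-fused α-methylene-γ-butyrolactone (6,12-olide; C8 OTBS; O9/O14 acetonide; C15 OPMB; (E)-C1=C2)
Conditions: PdCl2(PPh3)2 (10 mol%), SnCl2 (20 mol%), CO (7 atm), MeCN, 65 °C
Reagents that add atoms: carbon monoxide [C-]#[O+]
Why: palladium-catalysed cyclocarbonylation of a homopropargylic alcohol (alkoxycarbonyl–palladium formation at O6, syn addition across the alkyne, protonolysis) builds the α-methylene lactone in one step, with C12 coming from CO.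

Step 19
Reactants: 31 lactone acetonide
Product: 32 C9,C14-diol (lactone; C8 OTBS; C15 OPMB; (E)-C1=C2)
Conditions: PPTS, MeOH, rt
Reagents that add atoms: none
Why: acid-catalysed methanolysis removes the acetonide, while the hindered secondary TBS ether, the PMB ether and the lactone persist.

Step 20
Reactants: 32 diol
Product: 34 enal (C14 aldehyde on C10; C1=C10 with C2 trans to CHO; C9–OH free; C8 OTBS; C15 OPMB), via β,γ-unsaturated aldehyde 33 (not isolated)
Conditions: TEMPO (20 mol%), PhI(OAc)2, CH2Cl2, rt; then Et3N, 0 °C to rt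
Reagents that add atoms: none
Why: the oxoammonium oxidation takes only the primary C14 alcohol, and amine-mediated dienolisation with γ-protonation at C2 moves the double bond into conjugation with the thermodynamically preferred geometry (ring-cis, C2 trans to CHO), the free C9 hydroxyl being a poor leaving group.

Step 21
Reactants: 34 hydroxy enal
Product: 35 C9 acetate
Conditions: Ac2O, pyridine, DMAP (cat.), CH2Cl2, 0 °C
Reagents that add atoms: acetic anhydride CC(=O)OC(C)=O
Why: DMAP-catalysed acetylation of the only free hydroxyl (allylic C9–OH).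

Step 22
Reactants: 35 acetate
Product: 36 C8 alcohol
Conditions: HF·pyridine, pyridine, THF, 0 °C to rt
Reagents that add atoms: none
Why: fluoride cleavage of the only silyl ether under mildly acidic conditions frees C8–OH without harming the enal, the lactone or the acetate.

Step 23
Reactants: 36 C8 alcohol
Product: 37 C8 methacrylate (C15 OPMB)
Conditions: methacrylic anhydride, Et3N, DMAP, CH2Cl2, 0 °C to rt
Reagents that add atoms: methacrylic anhydride CC(=C)C(=O)OC(=O)C(C)=C
Why: DMAP-catalysed acylation with the anhydride esterifies the secondary C8 alcohol faster than the neighbouring acetate can migrate.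

Step 24
Reactants: 37 PMB ether
Product: 38 CNP0147326.4
Conditions: DDQ, CH2Cl2–pH 7 buffer (10:1), 0 °C
Reagents that add atoms: none
Why: oxidative PMB cleavage by DDQ (hydride abstraction, then hydrolysis of the oxocarbenium ion) is faster than oxidation of the liberated allylic alcohol and leaves the esters, the lactone and the enal untouched.

**Compound list**

1 | (S)-4-benzyl-1,3-oxazolidin-2-one | O=C1OC[C@H](Cc2ccccc2)N1 | starting material
2 | (E)-but-2-enoyl chloride | C/C=C/C(=O)Cl | starting material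
3 | (4S)-4-benzyl-3-[(2E)-but-2-enoyl]-1,3-oxazolidin-2-one | C/C=C/C(=O)N1[C@@H](Cc2ccccc2)COC1=O | intermediate
4 | ethyl (E)-4-oxobut-2-enoate | CCOC(=O)/C=C/C=O | starting material
5 | dibutylboron (Z)-dienolate of 3 | CCCCB(CCCC)O/C(=C\C=C)N1[C@@H](Cc2ccccc2)COC1=O | intermediate
6 | ethyl (2E,4R,5S)-5-{[(4S)-4-benzyl-2-oxo-1,3-oxazolidin-3-yl]carbonyl}-4-hydroxyhepta-2,6-dienoate | CCOC(=O)/C=C/[C@@H](O)[C@H](C=C)C(=O)N1[C@@H](Cc2ccccc2)COC1=O | intermediate
7 | ethyl (2E,4R,5R)-4-hydroxy-5-(hydroxymethyl)hepta-2,6-dienoate | CCOC(=O)/C=C/[C@@H](O)[C@H](C=C)CO | intermediate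
8 | ethyl (2E)-3-[(4R,5R)-5-ethenyl-2,2-dimethyl-1,3-dioxan-4-yl]prop-2-enoate | CCOC(=O)/C=C/[C@H]1OC(C)(C)OC[C@H]1C=C | intermediate
9 | (2E)-3-[(4R,5R)-5-ethenyl-2,2-dimethyl-1,3-dioxan-4-yl]prop-2-en-1-ol | OC/C=C/[C@H]1OC(C)(C)OC[C@H]1C=C | intermediate
10 | {(2R,3R)-3-[(4S,5R)-5-ethenyl-2,2-dimethyl-1,3-dioxan-4-yl]oxiran-2-yl}methanol | OC[C@H]1O[C@@H]1[C@H]2OC(C)(C)OC[C@H]2C=C | intermediate
11 | (Z)-1,4-dichlorobut-2-ene | ClC/C=C\CCl | starting material
12 | {(2R,3R)-3-[(4S,5R)-5-[(1E)-3-chloroprop-1-en-1-yl]-2,2-dimethyl-1,3-dioxan-4-yl]oxiran-2-yl}methanol | OC[C@H]1O[C@@H]1[C@H]2OC(C)(C)OC[C@H]2/C=C/CCl | intermediate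
13 | triethylsilyl ether of 12 | CC[Si](CC)(CC)OC[C@H]1O[C@@H]1[C@H]2OC(C)(C)OC[C@H]2/C=C/CCl | intermediate
14 | ethynyltrimethylsilane | C#C[Si](C)(C)C | starting material
15 | lithium (trimethylsilyl)acetylide | [Li]C#C[Si](C)(C)C | intermediate
16 | (1S,2S)-1-[(4S,5R)-5-[(1E)-3-chloroprop-1-en-1-yl]-2,2-dimethyl-1,3-dioxan-4-yl]-2-{[(triethylsilyl)oxy]methyl}-4-(trimethylsilyl)but-3-yn-1-ol | CC[Si](CC)(CC)OC[C@H](C#C[Si](C)(C)C)[C@H](O)[C@H]1OC(C)(C)OC[C@H]1/C=C/CCl | intermediate
17 | C8 tert-butyldimethylsilyl ether of 16 (bis-silyl ether) | CC[Si](CC)(CC)OC[C@H](C#C[Si](C)(C)C)[C@H](O[Si](C)(C)C(C)(C)C)[C@H]1OC(C)(C)OC[C@H]1/C=C/CCl | intermediate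
18 | (2S,3S)-3-[(tert-butyldimethylsilyl)oxy]-3-[(4S,5R)-5-[(1E)-3-chloroprop-1-en-1-yl]-2,2-dimethyl-1,3-dioxan-4-yl]-2-[(trimethylsilyl)ethynyl]propan-1-ol | OC[C@H](C#C[Si](C)(C)C)[C@H](O[Si](C)(C)C(C)(C)C)[C@H]1OC(C)(C)OC[C@H]1/C=C/CCl | intermediate
19 | (2R,3S)-3-[(tert-butyldimethylsilyl)oxy]-3-[(4S,5R)-5-[(1E)-3-chloroprop-1-en-1-yl]-2,2-dimethyl-1,3-dioxan-4-yl]-2-[(trimethylsilyl)ethynyl]propanal | O=C[C@H](C#C[Si](C)(C)C)[C@H](O[Si](C)(C)C(C)(C)C)[C@H]1OC(C)(C)OC[C@H]1/C=C/CCl | intermediate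
20 | 2-vinylcyclohexanol (C6–OH trans to C1-vinyl; C7 C≡C–SiMe3; C8 OTBS; O9/O14 acetonide) | O[C@H]1[C@H](C#C[Si](C)(C)C)[C@H](O[Si](C)(C)C(C)(C)C)[C@H]2OC(C)(C)OC[C@H]2[C@@H]1C=C | intermediate
21 | 2-vinylcyclohexanone (C6 ketone; otherwise as 20) | O=C1[C@H](C#C[Si](C)(C)C)[C@H](O[Si](C)(C)C(C)(C)C)[C@H]2OC(C)(C)OC[C@H]2[C@@H]1C=C | intermediate
22 | prop-2-yn-1-ol | C#CCO | starting material
23 | 1-methoxy-4-[(prop-2-yn-1-yloxy)methyl]benzene | C#CCOCc1ccc(OC)cc1 | intermediate
24 | lithium acetylide of 23 | [Li]C#CCOCc1ccc(OC)cc1 | intermediate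
25 | 1-alkynyl-2-vinylcyclohexanol (C6: OH and C≡C–CH2OPMB; otherwise as 21) | O[C@]1(C#CCOCc3ccc(OC)cc3)[C@H](C#C[Si](C)(C)C)[C@H](O[Si](C)(C)C(C)(C)C)[C@H]2OC(C)(C)OC[C@H]2[C@@H]1C=C | intermediate
26 | potassium alkoxide of 25 | [K+].[O-][C@]1(C#CCOCc3ccc(OC)cc3)[C@H](C#C[Si](C)(C)C)[C@H](O[Si](C)(C)C(C)(C)C)[C@H]2OC(C)(C)OC[C@H]2[C@@H]1C=C | intermediate
27 | ten-membered potassium allenolate (C6–O−; C6=C5=C4) | [K+].[O-]C1=C=C(COCc3ccc(OC)cc3)C/C=C/[C@@H]2COC(C)(C)O[C@@H]2[C@@H](O[Si](C)(C)C(C)(C)C)[C@H]1C#C[Si](C)(C)C | intermediate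
28 | cyclodeca-2,5-dienone (C6 ketone; ring-cis C4=C5 with CH2OPMB; (E)-C1=C2; C7 C≡C–SiMe3; C8 OTBS; O9/O14 acetonide) | O=C1/C=C(/COCc3ccc(OC)cc3)C/C=C/[C@@H]2COC(C)(C)O[C@@H]2[C@@H](O[Si](C)(C)C(C)(C)C)[C@H]1C#C[Si](C)(C)C | intermediate
29 | C6 allylic alcohol with C-silylated alkyne | O[C@@H]1/C=C(/COCc3ccc(OC)cc3)C/C=C/[C@@H]2COC(C)(C)O[C@@H]2[C@@H](O[Si](C)(C)C(C)(C)C)[C@H]1C#C[Si](C)(C)C | intermediate
30 | C6 allylic alcohol with terminal alkyne at C7 | O[C@@H]1/C=C(/COCc3ccc(OC)cc3)C/C=C/[C@@H]2COC(C)(C)O[C@@H]2[C@@H](O[Si](C)(C)C(C)(C)C)[C@H]1C#C | intermediate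
31 | trans-fused α-methylene lactone (C8 OTBS; O9/O14 acetonide; C15 OPMB; (E)-C1=C2) | C=C1C(=O)O[C@@H]2/C=C(/COCc3ccc(OC)cc3)C/C=C/[C@@H]4COC(C)(C)O[C@@H]4[C@@H](O[Si](C)(C)C(C)(C)C)[C@H]21 | intermediate
32 | C9,C14-diol of 31 | C=C1C(=O)O[C@@H]2/C=C(/COCc3ccc(OC)cc3)C/C=C/[C@H](CO)[C@H](O)[C@@H](O[Si](C)(C)C(C)(C)C)[C@H]21 | intermediate
33 | β,γ-unsaturated C14 aldehyde | C=C1C(=O)O[C@@H]2/C=C(/COCc3ccc(OC)cc3)C/C=C/[C@H](C=O)[C@H](O)[C@@H](O[Si](C)(C)C(C)(C)C)[C@H]21 | intermediate
34 | conjugated enal (C1=C10; C9–OH; C8 OTBS; C15 OPMB) | C=C1C(=O)O[C@@H]2/C=C(/COCc3ccc(OC)cc3)CC/C=C(/C=O)[C@H](O)[C@@H](O[Si](C)(C)C(C)(C)C)[C@H]21 | intermediate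
35 | C9 acetate of 34 | C=C1C(=O)O[C@@H]2/C=C(/COCc3ccc(OC)cc3)CC/C=C(/C=O)[C@H](OC(C)=O)[C@@H](O[Si](C)(C)C(C)(C)C)[C@H]21 | intermediate
36 | C8 alcohol (C9 OAc; C15 OPMB) | C=C1C(=O)O[C@@H]2/C=C(/COCc3ccc(OC)cc3)CC/C=C(/C=O)[C@H](OC(C)=O)[C@@H](O)[C@H]21 | intermediate
37 | C8 methacrylate (C15 OPMB) | C=C1C(=O)O[C@@H]2/C=C(/COCc3ccc(OC)cc3)CC/C=C(/C=O)[C@H](OC(C)=O)[C@@H](OC(=O)C(C)=C)[C@H]21 | intermediate
38 | CNP0147326.4: (6R,7S,8S,9S)-9-acetoxy-15-hydroxy-14-oxogermacra-1(10)E,4E,11(13)-trien-12,6-olid-8-yl methacrylate | C=C(C)C(=O)O[C@H]1[C@H]2C(=C)C(=O)O[C@@H]2/C=C(/CO)CC/C=C(/C=O)[C@@H]1OC(C)=O | target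

**Step count**

Total: 24 steps. Longest linear sequence: 23 steps (steps 1–13 and 15–24, from 1 to 38).

**Steps most likely to fail**

1. Step 16. The naked alkoxide may lose the acetylide again (retro-addition to ketone 21), or the product enone may be equilibrated by base into the conjugated 2,4-dienone before the quench.

2. Step 17. Facial selectivity of hydride delivery to the medium-ring enone may be poor or reversed.
Fallback: the C6-epimeric alcohol F1, obtained from 28 under the same conditions, is inverted instead of avoided. Mitsunobu esterification (4-nitrobenzoic acid, PPh3, DIAD) gives the 4-nitrobenzoate F2 with the required C6 configuration, and methanolysis (K2CO3, MeOH) returns to alcohol 30.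

3. Step 18. Under palladium, tin chloride and heat the allylic C6 alcohol may ionise, the skipped diene may migrate through palladium hydride species, or the acetonide may be lost.
Fallback: from 30, hydrostannation at the inner alkyne carbon (Bu3SnH, Mo(CO)3(CNtBu)3) gives the 1-stannylvinyl alcohol F3. Iododestannylation (I2, 0 °C) gives the 1-iodovinyl alcohol F4. Carbonylative lactonisation under mild conditions (Pd(PPh3)4, CO 1 atm, Et3N, MeCN) then returns to lactone 31.

**Further compounds**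

F1 | step 17 | C6 epimer of 30 | O[C@H]1/C=C(/COCc3ccc(OC)cc3)C/C=C/[C@@H]2COC(C)(C)O[C@@H]2[C@@H](O[Si](C)(C)C(C)(C)C)[C@H]1C#C
F2 | step 17 | 4-nitrobenzoate of 30 | O=C(O[C@@H]1/C=C(/COCc3ccc(OC)cc3)C/C=C/[C@@H]2COC(C)(C)O[C@@H]2[C@@H](O[Si](C)(C)C(C)(C)C)[C@H]1C#C)c1ccc(cc1)[N+](=O)[O-]
F3 | step 18 | 1-(tributylstannyl)vinyl alcohol from 30 | O[C@@H]1/C=C(/COCc3ccc(OC)cc3)C/C=C/[C@@H]2COC(C)(C)O[C@@H]2[C@@H](O[Si](C)(C)C(C)(C)C)[C@H]1C(=C)[Sn](CCCC)(CCCC)CCCC
F4 | step 18 | 1-iodovinyl alcohol from 30 | O[C@@H]1/C=C(/COCc3ccc(OC)cc3)C/C=C/[C@@H]2COC(C)(C)O[C@@H]2[C@@H](O[Si](C)(C)C(C)(C)C)[C@H]1C(I)=C
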